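The data were computed with made-up constants; scatter was added.

A small charge of D, 4.00 mM, stands beside solid J and L in a flask that makes E, and E stops early.

| flask | J | L | D | temperature | remark | time |
|---|---|---|---|---|---|---|
| theta | 0.20 M | 0.22 M | 4 mM | 25 °C | the very flask that is asked about, followed so far |  |
| epsilon | 0.20 M | 0.22 M | 4 mM | 20 °C | run made earlier |  |
| flask | 0.20 M | 0.220 M | 4.00 mM | 25 °C |  | 1.0 h |

| run | time / min | E / % |
|---|---|---|
| theta | 2.00 | 5.7 |
| theta | 6.00 | 19.2 |
| theta | 10.0 | 29.2 |
| theta | 15.0 | 35.2 |
| theta | 20.0 | 39.0 |
| theta | 30.0 | 40.2 |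
| theta | 40.0 | 41.4 |
| epsilon | 2.00 | 3.1 |
| epsilon | 6.00 | 15.6 |
| epsilon | 10.0 | 28.7 |
| epsilon | 15.0 | 40.5 |
| epsilon | 20.0 | 47.7 |
| epsilon | 30.0 | 53.2 |
| epsilon | 40.0 | 52.7 |

(readings scatter by 1 percentage point)

- grey: at 1.0 h raise the temperature by 20 K, then wait 1.0 h
- ochre: at 1.0 h take out 90 % of the E then present, then wait 1.0 h
- green: at 1.0 h add L, 50.0 % of the amount charged, then wait 1.0 h
- red: change nothing and wait 1.0 h more

- as a solid, counted per litre of solution: J
- E that was removed still counts
- at the start none of J is in solution
- additions bring no volume worth counting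

1. E, in percent of the J first charged, at 1.0 h
2. which option adds most E ("none" when 2 percentage points or less is all one gets) (grey / ochre / green / red / none)
3. E present, with what was taken out counted in, in percent of the J first charged, after ochre
4. E present, with what was taken out counted in, in percent of the J first charged, after green

1. At 40.0 min, E reads 41.4 % of the J charged in the theta run at 25 °C and 52.7 % in the epsilon run at 20 °C, so the warmer flask stands lower.

2. This reckoning takes L, charged at 1.10 equivalents to J, as the limiting reagent: L goes to E, one L for each E, and also goes away by itself, more so when warmer. The readings do not separate this from an equilibrium.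

3. Two amounts then count, E at the stop and L charged. Their ratio, 37.6 % in the theta run at its last reading, is read as the share of L that reaches E. The epsilon run reads 47.9 %, which is more.

4. If L has ended at the stop, this flask stands near 41.4 % at 1.0 h, and waiting, warming or taking E out gives no more E. Green's new L, at the same share, adds 21 percentage points of the J charged, reaching 62.1 %, so this reckoning picks green.

5. The forecast differs on the cause, saying “An exothermic equilibrium explains this best.” It gives 41 % now, picks ochre, and puts ochre at 62 % and green at 59 %.

6. The flask gives 40.2 % at 1.0 h. The best option is green, which adds 34 points and ends at 74.1 %, while ochre adds 0 points and ends at 40.2 %.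

    J ⇌ G, rate k1*(cs1 - [G]) while solid is left; crystals form when [G] > cs1 (solubility = 0.150 M, k = 0.0920 /min)
    G + L → E (k = 2.40 /M/min, Ea = 65.0 kJ/mol)
    L → X (k = 0.0460 /min, Ea = 94.0 kJ/mol)
    J + D → Q (k = 53.0 /M/min, Ea = 62.0 kJ/mol)
    L → Z (k = 0.0680 /min, Ea = 89.0 kJ/mol)
    (constants at 25 °C)

7. In the asked flask, L stands at 0 % of its charge at 60.0 min. The L added in green reached E with a share of 61.8 %, more than the share read from the theta run. A flask like this one but charged with 0.80 M of J keeps to the theta reading: the share gives 10.3 % of its J as E, and that flask gives 10.0 %.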